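At 1.33 h the solid electrophile stands at 59% in summer and 55% in spring, so the two runs feed the solution at a similar pace. Yet at 3.00 h you read 56% of product in summer and 82% in spring, so the nucleophile charge matters downstream.

| flask | solid electrophile | nucleophile | remark | time |
|---|---|---|---|---|
| summer | 0.45 M | 0.61 M | run made earlier |  |
| spring | 0.45 M | 1.4 M | run made earlier |  |
| alpha | 0.45 M | 1.10 M |  | 4.0 h |
| epsilon | 0.45 M | 0.540 M |  | 4.0 h |

| run | time / h | solid electrophile / % | product / % |
|---|---|---|---|
| summer | 0.250 | 90 | 1 |
| summer | 0.417 | 84 | 9 |
| summer | 0.833 | 73 | 13 |
| summer | 1.33 | 59 | 25 |
| summer | 3.00 | 20 | 56 |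
| spring | 0.250 | 91 | 4 |
| spring | 0.417 | 86 | 11 |
| spring | 0.833 | 69 | 21 |
| spring | 1.33 | 55 | 33 |
| spring | 3.00 | 6 | 82 |

(each reading ± 2 percentage points)

- part of the solid electrophile that has reacted (what has only dissolved counts as not reacted) at the end, alpha
- part of the solid electrophile that has reacted (what has only dissolved counts as not reacted) at the end, epsilon
- what raising the concentration of nucleophile from its lowest to its highest value here does to the part of the solid electrophile that has reacted (what has only dissolved counts as not reacted) (changes below 5 percentage points count as none) (it falls / no change / it rises)

- what was read earlier has a scatter of 2 percentage points, one standard deviation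
- at the start none of the solid electrophile is in solution
- what has only dissolved of solid electrophile counts as not reacted

Climb the ladder in hours, fastest rung first. The dissolved material in spring turns over in its dissolved share divided by its product rate over the last interval:

0.409 h

Scaled to the charge of epsilon, at full nucleophile, that becomes:

1.06 h

The solid empties, at the summer pace, in:

3.24 h

Both are shorter than the asked 4.0 h, so in epsilon the clock is not the top rung; the nucleophile's purse may be. My own assumption is that the acid each product sets free takes up a second nucleophile. Then the paired budget, the product in percent of the solid charged that the nucleophile can pay for at two per product, is: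

60.0%

That makes nucleophile the limiting reagent in epsilon, and I expect somewhat below this. Alpha's budget is 122%, above the charge, so there I expect time to count, and conversion to rise with nucleophile.

The forecast gives 93% (87% to 97%) for alpha, 67% (60% to 74%) for epsilon, and says it rises. It reasons "Assuming 1:1 stoichiometry, product rate", and its epsilon stands above my budget.

The flask gives 90.0% for alpha and 54.5% for epsilon; it rises, by 35 percentage points.

    electrophile + nucleophile → acid set free + product (k = 7.80 × 10⁻⁴ M⁻¹ s⁻¹)
    solid electrophile ⇌ electrophile, rate k2*(cs2 - [electrophile]) while solid is left; crystals form when [electrophile] > cs2 (solubility = 0.260 M, k = 1.90 × 10⁻⁴ s⁻¹)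
    nucleophile + acid set free ⇌ protonated nucleophile, settled at all times (K = 12000 M⁻¹)

Epsilon stands under its budget of 60.0%, with free nucleophile down to 9.22% of its charge and 0.245 M of protonated nucleophile against 0.245 M of product, while 45% of the charged solid electrophile is still there, solid or dissolved. At 40.0 h epsilon reaches 63.9%, a little past the budget, with 0.0358 M of acid set free and unbound. The neighbour, epsilon with 0.22 M of nucleophile, has a budget of 24.4%; at 4.00 h it gives 23.5%, and the largest share of its solid electrophile stands as electrophile, 48.4%.

The earlier runs and the new flask come from a simulation on assumed constants; the scatter is artificial.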